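Spring is the plain flask, with each charge in from the start. Summer feeds the starting material and dawn feeds the partner, both over 5.0 min, and you want the target at 6.0 min.

| flask | starting material | partner | protic impurity | remark | time |
|---|---|---|---|---|---|
| Tuesday's | 0.064 M | 0.128 M | 0.0128 M | run made earlier |  |
| Thursday's | 0.064 M | 0.128 M | 0.0064 M | run made earlier |  |
| Wednesday's | 0.064 M | 0.128 M | 0.0096 M | run made earlier |  |
| Monday's | 0.096 M | 0.128 M | 0.0128 M | run made earlier |  |
| summer | 0.064 M (fed, over 5.0 min) | 0.128 M | 0.0128 M | all else is in the flask from the start; the feed brings no volume worth counting | 6.0 min |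
| spring | 0.064 M | 0.128 M | 0.0128 M | everything together at the start | 6.0 min |
| dawn | 0.064 M | 0.128 M (fed, over 5.0 min) | 0.0128 M | all else is in the flask from the start; the feed brings no volume worth counting | 6.0 min |

| run | time / min | target / % |
|---|---|---|
| Tuesday's | 0.667 | 8.3 |
| Tuesday's | 1.33 | 19.7 |
| Tuesday's | 2.00 | 27.5 |
| Tuesday's | 3.00 | 36.1 |
| Tuesday's | 4.00 | 42.0 |
| Thursday's | 0.333 | 2.3 |
| Thursday's | 0.833 | 11.8 |
| Thursday's | 1.50 | 22.4 |
| Thursday's | 2.50 | 32.9 |
| Thursday's | 4.00 | 43.0 |
| Wednesday's | 0.333 | 2.8 |
| Wednesday's | 0.833 | 11.6 |
| Wednesday's | 1.50 | 21.4 |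
| Wednesday's | 2.50 | 33.1 |
| Wednesday's | 4.00 | 42.6 |
| Monday's | 0.667 | 8.7 |
| Monday's | 1.33 | 16.6 |
| Monday's | 2.00 | 22.7 |
| Monday's | 3.00 | 30.4 |
| Monday's | 4.00 | 33.7 |

(each reading ± 0.5 percentage points)

* the flask that comes out highest in amount of target, in percent of the starting material charged, or "all alike" when all lie within 1.5 percentage points (summer / spring / dawn / all alike)
* target at the end, in percent of the starting material charged, summer
* target at the end, in percent of the starting material charged, spring
* target at the end, in percent of the starting material charged, dawn

- in percentages every species weighs as the starting material in it: one homo dimer or side product counts as two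
- steps thought possible: starting material + partner <-> intermediate A; intermediate B -> target; starting material <-> intermediate C; intermediate A <-> intermediate B; 2 starting material -> homo dimer; partner + protic impurity -> quenched reagent; starting material + intermediate A -> side product

A steady feed enters on average halfway through, so at the reading the fed charge has had the time minus half the feed: its mean age, or mean residence time, 3.50 min.

Here is my reckoning. Tuesday's run has spring's recipe, and at the mean age of 3.50 min, halfway between its readings at 3.00 min and 4.00 min, it stands at 39.0%, so summer starts from that. Slow feeding may also spare the loss seen on Monday, whose charge of starting material was larger and which read 8.3 percentage points lower at 4.00 min. Adding that back whole gives 47.3%. Tuesday needs 5.3 points more in the 2.00 min after its last reading, less than the 5.9 points of its last minute, so I put spring above summer.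

The forecast differs from me and names summer: summer 51% (44% to 57%), spring 49%, dawn 36%. Its ground: “Feeding starting material (summer) suppresses this loss but leaves less reaction time”.

The flasks give summer 44.2%, spring 48.8% and dawn 35.2%, so spring comes highest.

    starting material + partner ⇌ intermediate A (K = 11.0 M⁻¹, k = 1.30 M⁻¹ s⁻¹)
    intermediate B → target (k = 0.0460 s⁻¹)
    starting material ⇌ intermediate C (K = 0.320, k = 0.660 s⁻¹)
    intermediate A ⇌ intermediate B (K = 1.50, k = 0.0140 s⁻¹)
    2 starting material → homo dimer (k = 9.30 × 10⁻⁴ M⁻¹ s⁻¹)
    partner + protic impurity → quenched reagent (k = 3.10 M⁻¹ s⁻¹)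
    starting material + intermediate A → side product (k = 0.330 M⁻¹ s⁻¹)

Summer's 44.2% lies between the 39.0% read at its mean age of 3.50 min and the 47.3% with Monday's loss added back, and its side product stands at 25.4% against spring's 40.7%. Now shorten dawn's feed to 0.500 min: the mean age grows from 3.50 min to 5.75 min, and at Tuesday's 5.9 points a minute those 2.25 min reckon dawn's 35.2% up to 48.4%. That shortened dawn flask gives 47.6%.

The data come from a simulation with constants of no real substance; scatter was added.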